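**Plan**
- Retrosynthesis: the butenolide is cut at C4–CH2, C2–C3 and O1–C2, giving an (R)-1-alkyn-3-ol, a silylmethyl Grignard reagent (masked CH2OH) and CO2. The side-chain C(CH2OH)=CH alkene is then cut at its bond to the homofarnesyl chain, the alkyne–CH2OH bond to formaldehyde, and the carbinol–CH2 bond to 3-(trimethylsilyl)propynal plus an allenylboronate.
- Enabling feature: the ring O1–C2(=O)–C3(H)=C4(CH2OH)–C5(H) is the lactone of a γ-hydroxy enoic acid with the carboxyl cis to the C5 oxygen. Its C3=C4 unit (H on C3, one carbon on C4) is therefore the anti adduct of a C1 carbanion and CO2 across a terminal alkyne attached to the C5 carbinol.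
- Forward order: C3 + C3 gives the diynol, then C1 (formaldehyde), then C16 (homofarnesyl, from farnesol by one-carbon homologation). After silyl adjustment the only ring, the butenolide, closes in step 11; Tamao oxidation and desilylation finish.
- Stereochemistry: C5 (R) comes from the (R)-TRIP-catalysed propargylation and its C–O bond is never broken afterwards. The C(CH2OH)=CH geometry and the cis acid/alcohol relationship come from two alkoxide-directed anti-carbomagnesiations; the two E-alkenes come from (2E,6E)-farnesol.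

Key step: step 11

Remark: butenolide atoms are numbered O1, C2 (C=O), C3, C4, C5. The (R)-enantiomer of TRIP is assumed to direct attack to the Re face of the ynal, as it does with aryl and alkenyl aldehydes; if the sense were opposite, the (S)-acid would be used.

**Step 1**
Reactants: 1 3-(trimethylsilyl)prop-2-ynal; 2 allenylboronic acid pinacol ester
Product: 4 (3R)-1-(trimethylsilyl)hexa-1,5-diyn-3-ol, via pinacol borate 3 (not isolated)
Conditions: (R)-TRIP (5 mol%), 4 Å MS, toluene, −30 °C; aqueous work-up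
Reagents that add atoms: none
Why: Chiral phosphoric acid-catalysed propargylation of an aldehyde with an allenylboronate runs through a closed six-membered SE2′ transition state that gives only the homopropargylic alcohol, and the (R)-acid should expose the Re face of the ynal, which sets the later C5 as (R), the low temperature keeping the uncatalysed pathway slow.

**Step 2**
Reactants: 4 (3R)-1-(trimethylsilyl)hexa-1,5-diyn-3-ol
Product: 5 tert-butyldimethyl{[(3R)-1-(trimethylsilyl)hexa-1,5-diyn-3-yl]oxy}silane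
Conditions: TBSCl, imidazole, DMF, 0 °C → rt
Reagents that add atoms: tert-butyldimethylsilyl chloride, CC(C)(C)[Si](C)(C)Cl
Why: Standard imidazole-promoted silylation gives an ether that is stable to n-BuLi and Grignard reagents and, unlike a free alkoxide, cannot direct carbometalation of the neighbouring silyl alkyne in step 8.

**Step 3**
Reactants: 5 tert-butyldimethyl{[(3R)-1-(trimethylsilyl)hexa-1,5-diyn-3-yl]oxy}silane
Product: 7 (5R)-5-[(tert-butyldimethylsilyl)oxy]-7-(trimethylsilyl)hepta-2,6-diyn-1-ol, via lithium acetylide 6 (not isolated)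
Conditions: n-BuLi, THF, −78 °C; (CH2O)n, −78 °C → rt; aq. NH4Cl
Reagents that add atoms: paraformaldehyde (as formaldehyde), C=O
Why: The terminal alkyne C–H is by far the most acidic site, so n-BuLi should give acetylide 6 cleanly, and its 1,2-addition to formaldehyde (acetylide hydroxymethylation) furnishes the 2-alkyn-1-ol needed for directed carbometalation.

**Step 4**
Reactants: 8 (2E,6E)-farnesol
Product: 9 (2E,6E)-farnesal
Conditions: TEMPO (10 mol%), PhI(OAc)2, CH2Cl2, rt
Reagents that add atoms: none
Why: TEMPO/PhI(OAc)2 oxidation of a primary allylic alcohol stops at the enal and proceeds through the oxoammonium salt without acid or base strong enough to scramble the 2E alkene.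

**Step 5**
Reactants: 9 (2E,6E)-farnesal
Product: 10 (3E,7E)-4,8,12-trimethyltrideca-1,3,7,11-tetraene
Conditions: Ph3PCH3Br, n-BuLi, THF, 0 °C; then 9, 0 °C → rt
Reagents that add atoms: methyltriphenylphosphonium bromide, C[P+](c1ccccc1)(c1ccccc1)c1ccccc1.[Br-]
Why: Wittig methylenation with the unstabilised ylide converts the enal into the terminal diene without touching the existing E-alkenes.

**Step 6**
Reactants: 10 (3E,7E)-4,8,12-trimethyltrideca-1,3,7,11-tetraene
Product: 12 (3E,7E)-homofarnesol, via alkylborane 11 (not isolated)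
Conditions: 9-BBN, THF, 0 °C → rt; then aq. NaOH, 30% H2O2, 0 °C → rt
Reagents that add atoms: hydrogen peroxide, OO
Why: In this hydroboration–oxidation 9-BBN should add anti-Markovnikov only to the monosubstituted terminal alkene of the diene, leaving the three trisubstituted alkenes untouched, and alkaline peroxide converts borane 11 into the primary homoallylic alcohol.

**Step 7**
Reactants: 12 (3E,7E)-homofarnesol
Product: 13 (3E,7E)-homofarnesyl bromide
Conditions: CBr4, PPh3, CH2Cl2, 0 °C
Reagents that add atoms: carbon tetrabromide, BrC(Br)(Br)Br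
Why: Appel bromination is an SN2 displacement of the oxyphosphonium group at a primary carbon, and because the position is homoallylic no allylic transposition can occur.

**Step 8**
Reactants: 13 (3E,7E)-homofarnesyl bromide; 7 (5R)-5-[(tert-butyldimethylsilyl)oxy]-7-(trimethylsilyl)hepta-2,6-diyn-1-ol
Product: 16 (2E,5R)-5-[(tert-butyldimethylsilyl)oxy]-2-[(3E,7E)-4,8,12-trimethyltrideca-3,7,11-trien-1-yl]-7-(trimethylsilyl)hept-2-en-6-yn-1-ol, via homofarnesylmagnesium bromide 14 (not isolated), via alkenylmagnesium chelate 15 (not isolated)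
Conditions: 13 (3 equiv), Mg, Et2O, reflux; then 7, CuI (15 mol%), Et2O, −10 °C → rt; aq. NH4Cl
Reagents that add atoms: none
Why: In this copper-catalysed anti-carbomagnesiation of a 2-alkyn-1-ol the magnesium alkoxide of 7 (formed by the first equivalent of 14) directs the alkyl group to C2 and the metal to C3 in the five-membered chelate 15, so protonation leaves the homofarnesyl chain cis to C4 as in the target alkene, while the OTBS group cannot chelate and the silyl-capped alkyne, lacking an alkoxide, is not attacked.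

**Step 9**
Reactants: 16 (2E,5R)-5-[(tert-butyldimethylsilyl)oxy]-2-[(3E,7E)-4,8,12-trimethyltrideca-3,7,11-trien-1-yl]-7-(trimethylsilyl)hept-2-en-6-yn-1-ol
Product: 17 (2E,5R)-2-[(3E,7E)-4,8,12-trimethyltrideca-3,7,11-trien-1-yl]hept-2-en-6-yne-1,5-diol
Conditions: TBAF (2.5 equiv), THF, 0 °C → rt
Reagents that add atoms: none
Why: Fluoride desilylation cleaves the secondary O–TBS ether and the alkynyl C–SiMe3 bond in one operation without touching the carbinol C–O bond, so the configuration is retained.

**Step 10**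
Reactants: 17 (2E,5R)-2-[(3E,7E)-4,8,12-trimethyltrideca-3,7,11-trien-1-yl]hept-2-en-6-yne-1,5-diol
Product: 18 (3R,5E,9E,13E)-6-{[(tert-butyldimethylsilyl)oxy]methyl}-10,14,18-trimethylnonadeca-5,9,13,17-tetraen-1-yn-3-ol
Conditions: TBSCl (1.05 equiv), imidazole, CH2Cl2, −20 → 0 °C
Reagents that add atoms: tert-butyldimethylsilyl chloride, CC(C)(C)[Si](C)(C)Cl
Why: In this kinetically selective silylation the unhindered primary allylic hydroxyl should react much faster than the secondary propargylic one, which must stay free to direct the key step.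

**Step 11**
Reactants: 18 (3R,5E,9E,13E)-6-{[(tert-butyldimethylsilyl)oxy]methyl}-10,14,18-trimethylnonadeca-5,9,13,17-tetraen-1-yn-3-ol; 19 (chloromethyl)(isopropoxy)dimethylsilane
Product: 23 (5R)-5-[(2E,6E,10E)-3-{[(tert-butyldimethylsilyl)oxy]methyl}-7,11,15-trimethylhexadeca-2,6,10,14-tetraen-1-yl]-4-{[isopropoxy(dimethyl)silyl]methyl}furan-2(5H)-one, via silylmethyl Grignard reagent 20 (not isolated), via alkenylmagnesium chelate 21 (not isolated), via hydroxy acid 22 (not isolated)
Conditions: 19 (3.5 equiv), Mg, THF, reflux; then 18, CuI (10 mol%), THF–Et2O, −20 °C → rt; CO2 (gas), −20 °C → rt; 1 M HCl to pH 3, 0 °C → rt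
Reagents that add atoms: carbon dioxide, O=C=O
Why: The first equivalent of 20 turns 18 into its magnesium alkoxide, which holds the copper/magnesium reagent beside the terminal alkyne so that the silylmethyl group is delivered to the internal carbon (C4) anti to the metal, giving the five-membered O–Mg–C3=C4–C5 chelate 21 with magnesium on C3 cis to C5 (C4–CH2 bond). CO2 then inserts into the C3–Mg bond with retention of alkene geometry (C2–C3 bond), and acidification releases hydroxy acid 22, whose carboxyl and C5 hydroxyl are cis and close the butenolide by 5-exo-trig acyl substitution (O1–C2 bond). The closest known reaction type is the copper-catalysed anti-carbomagnesiation of propargylic alcohols, which accepts terminal alkynes and silylmethyl Grignard reagents and whose chelated alkenylmagnesium intermediates are known to give butenolides on carboxylation. No stereocentre is created; C5 stays an alkoxide or alcohol throughout and its C–O bond is never broken, so the (R) configuration of 18 should pass unchanged into 23. The step needs regioselectivity (carbon to C4, metal to C3) and anti stereoselectivity, both secured by the C5 alkoxide chelate, and chemoselectivity follows because 18 has one free hydroxyl and one alkyne, its other alkenes being unactivated and the TBS ether inert; the acid work-up is kept cold and brief so that the Si–OiPr and O–TBS groups survive.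

**Step 12**
Reactants: 23 (5R)-5-[(2E,6E,10E)-3-{[(tert-butyldimethylsilyl)oxy]methyl}-7,11,15-trimethylhexadeca-2,6,10,14-tetraen-1-yl]-4-{[isopropoxy(dimethyl)silyl]methyl}furan-2(5H)-one
Product: 24 (5R)-5-[(2E,6E,10E)-3-{[(tert-butyldimethylsilyl)oxy]methyl}-7,11,15-trimethylhexadeca-2,6,10,14-tetraen-1-yl]-4-(hydroxymethyl)furan-2(5H)-one
Conditions: KF, KHCO3, 30% H2O2, THF–MeOH (1:1), 0 °C → rt
Reagents that add atoms: hydrogen peroxide, OO
Why: In the Tamao oxidation fluoride and hydroperoxide add to the alkoxysilane, the CH2 group migrates from silicon to oxygen and hydrolysis releases the primary alcohol, while the bicarbonate buffer should keep the medium mild enough for the lactone, the C5 stereocentre and the TBS ether.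

**Step 13**
Reactants: 24 (5R)-5-[(2E,6E,10E)-3-{[(tert-butyldimethylsilyl)oxy]methyl}-7,11,15-trimethylhexadeca-2,6,10,14-tetraen-1-yl]-4-(hydroxymethyl)furan-2(5H)-one
Product: 25 Hippolide E
Conditions: HF·pyridine, pyridine, THF, 0 °C → rt
Reagents that add atoms: none
Why: Fluoride-mediated cleavage of the primary TBS ether with pyridine-buffered HF·pyridine is neither basic enough to enolise the butenolide at C5 nor acidic enough to ionise the allylic alcohols.

**Compound list**
1 | 3-(trimethylsilyl)prop-2-ynal | C[Si](C)(C)C#CC=O | starting material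
2 | allenylboronic acid pinacol ester | C=C=CB1OC(C)(C)C(C)(C)O1 | starting material
3 | 4,4,5,5-tetramethyl-2-{[(3R)-1-(trimethylsilyl)hexa-1,5-diyn-3-yl]oxy}-1,3,2-dioxaborolane (pinacol borate of 4, formed in situ) | C[Si](C)(C)C#C[C@H](OB1OC(C)(C)C(C)(C)O1)CC#C | intermediate
4 | (3R)-1-(trimethylsilyl)hexa-1,5-diyn-3-ol | C[Si](C)(C)C#C[C@H](O)CC#C | intermediate
5 | tert-butyldimethyl{[(3R)-1-(trimethylsilyl)hexa-1,5-diyn-3-yl]oxy}silane | C[Si](C)(C)C#C[C@H](O[Si](C)(C)C(C)(C)C)CC#C | intermediate
6 | lithium acetylide of 5 (formed in situ) | [Li]C#CC[C@@H](O[Si](C)(C)C(C)(C)C)C#C[Si](C)(C)C | intermediate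
7 | (5R)-5-[(tert-butyldimethylsilyl)oxy]-7-(trimethylsilyl)hepta-2,6-diyn-1-ol | OCC#CC[C@@H](O[Si](C)(C)C(C)(C)C)C#C[Si](C)(C)C | intermediate
8 | (2E,6E)-farnesol | CC(C)=CCC/C(C)=C/CC/C(C)=C/CO | starting material
9 | (2E,6E)-farnesal | CC(C)=CCC/C(C)=C/CC/C(C)=C/C=O | intermediate
10 | (3E,7E)-4,8,12-trimethyltrideca-1,3,7,11-tetraene | CC(C)=CCC/C(C)=C/CC/C(C)=C/C=C | intermediate
11 | B-[(3E,7E)-4,8,12-trimethyltrideca-3,7,11-trien-1-yl]-9-borabicyclo[3.3.1]nonane (formed in situ) | CC(C)=CCC/C(C)=C/CC/C(C)=C/CCB1C2CCCC1CCC2 | intermediate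
12 | (3E,7E)-homofarnesol, (3E,7E)-4,8,12-trimethyltrideca-3,7,11-trien-1-ol | CC(C)=CCC/C(C)=C/CC/C(C)=C/CCO | intermediate
13 | (3E,7E)-homofarnesyl bromide, (3E,7E)-1-bromo-4,8,12-trimethyltrideca-3,7,11-triene | CC(C)=CCC/C(C)=C/CC/C(C)=C/CCBr | intermediate
14 | homofarnesylmagnesium bromide (formed in situ) | CC(C)=CCC/C(C)=C/CC/C(C)=C/CC[Mg]Br | intermediate
15 | 2,5-dihydro-1,2-oxamagnesole chelate from 7: Mg bonded to O and to C3, homofarnesyl on C2, (R)-CH2CH(OTBS)C≡CSiMe3 on C3 (formed in situ) | CC(C)=CCC/C(C)=C/CC/C(C)=C/CCC1=C(C[C@@H](O[Si](C)(C)C(C)(C)C)C#C[Si](C)(C)C)[Mg]OC1 | intermediate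
16 | (2E,5R)-5-[(tert-butyldimethylsilyl)oxy]-2-[(3E,7E)-4,8,12-trimethyltrideca-3,7,11-trien-1-yl]-7-(trimethylsilyl)hept-2-en-6-yn-1-ol | CC(C)=CCC/C(C)=C/CC/C(C)=C/CC/C(=C\C[C@@H](O[Si](C)(C)C(C)(C)C)C#C[Si](C)(C)C)CO | intermediate
17 | (2E,5R)-2-[(3E,7E)-4,8,12-trimethyltrideca-3,7,11-trien-1-yl]hept-2-en-6-yne-1,5-diol | CC(C)=CCC/C(C)=C/CC/C(C)=C/CC/C(=C\C[C@@H](O)C#C)CO | intermediate
18 | (3R,5E,9E,13E)-6-{[(tert-butyldimethylsilyl)oxy]methyl}-10,14,18-trimethylnonadeca-5,9,13,17-tetraen-1-yn-3-ol | CC(C)=CCC/C(C)=C/CC/C(C)=C/CC/C(=C\C[C@@H](O)C#C)CO[Si](C)(C)C(C)(C)C | intermediate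
19 | (chloromethyl)(isopropoxy)dimethylsilane | CC(C)O[Si](C)(C)CCl | starting material
20 | (isopropoxydimethylsilyl)methylmagnesium chloride (formed in situ) | CC(C)O[Si](C)(C)C[Mg]Cl | intermediate
21 | 2,5-dihydro-1,2-oxamagnesole chelate from 18: Mg bonded to O1 and C3, silylmethyl on C4, (R)-C5 bearing the side chain (formed in situ) | CC(C)=CCC/C(C)=C/CC/C(C)=C/CC/C(=C\C[C@H]1O[Mg]C=C1C[Si](C)(C)OC(C)C)CO[Si](C)(C)C(C)(C)C | intermediate
22 | (2E,4R,6E,10E,14E)-7-{[(tert-butyldimethylsilyl)oxy]methyl}-4-hydroxy-3-{[isopropoxy(dimethyl)silyl]methyl}-11,15,19-trimethylicosa-2,6,10,14,18-pentaenoic acid, carboxyl cis to C4–OH (formed in situ) | CC(C)=CCC/C(C)=C/CC/C(C)=C/CC/C(=C\C[C@@H](O)/C(C[Si](C)(C)OC(C)C)=C\C(=O)O)CO[Si](C)(C)C(C)(C)C | intermediate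
23 | (5R)-5-[(2E,6E,10E)-3-{[(tert-butyldimethylsilyl)oxy]methyl}-7,11,15-trimethylhexadeca-2,6,10,14-tetraen-1-yl]-4-{[isopropoxy(dimethyl)silyl]methyl}furan-2(5H)-one | CC(C)=CCC/C(C)=C/CC/C(C)=C/CC/C(=C\C[C@H]1OC(=O)C=C1C[Si](C)(C)OC(C)C)CO[Si](C)(C)C(C)(C)C | intermediate
24 | (5R)-5-[(2E,6E,10E)-3-{[(tert-butyldimethylsilyl)oxy]methyl}-7,11,15-trimethylhexadeca-2,6,10,14-tetraen-1-yl]-4-(hydroxymethyl)furan-2(5H)-one | CC(C)=CCC/C(C)=C/CC/C(C)=C/CC/C(=C\C[C@H]1OC(=O)C=C1CO)CO[Si](C)(C)C(C)(C)C | intermediate
25 | Hippolide E, (5R)-4-(hydroxymethyl)-5-[(2E,6E,10E)-3-(hydroxymethyl)-7,11,15-trimethylhexadeca-2,6,10,14-tetraen-1-yl]furan-2(5H)-one | CC(C)=CCC/C(C)=C/CC/C(C)=C/CC/C(=C\C[C@H]1OC(=O)C=C1CO)CO | target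

**Step count and risks**
Total steps: 13. Longest linear sequence: 10 steps (steps 4–13, from farnesol 8).

Step 12, Tamao oxidation. The C4–CH2–Si bond is vinylogous to the lactone carbonyl, so fluoride or bicarbonate may cleave it through the lactone dienolate (protodesilylation) faster than the silicon-to-oxygen shift occurs; base-induced epimerisation at C5 is a second danger. The fallback oxidises the C–Si bond before the carbonyl exists. Setting out from 18, the copper-catalysed carbomagnesiation with 20 is run as in step 11 but chelate 21 is quenched with iodine, which should give (1E,3R,5E,9E,13E)-6-{[(tert-butyldimethylsilyl)oxy]methyl}-1-iodo-2-{[isopropoxy(dimethyl)silyl]methyl}-10,14,18-trimethylnonadeca-1,5,9,13,17-pentaen-3-ol F1. Tamao oxidation of this unactivated allylsilane (KF, KHCO3, H2O2, THF–MeOH) should then give (1Z,3R,5E,9E,13E)-6-{[(tert-butyldimethylsilyl)oxy]methyl}-2-(hydroxymethyl)-1-iodo-10,14,18-trimethylnonadeca-1,5,9,13,17-pentaen-3-ol F2. Palladium-catalysed carbonylative lactonisation (CO 1 atm, PdCl2(PPh3)2, K2CO3, THF, 50 °C) closes the ring; only the secondary hydroxyl is cis to the C–I bond, so the route is rejoined at 24.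

Step 11, carbomagnesiation–carboxylation. The Grignard reagent may deprotonate the terminal alkyne, carbometalation of the hindered secondary alkoxide may stall, or chelate 21 may be protonated before CO2 is captured. The fallback makes the same three bonds in two operations by ynoate conjugate addition. Setting out from 18, the dianion (n-BuLi, 2.1 equiv, THF, −78 °C) is C-acylated with methyl chloroformate to give methyl (4R,6E,10E,14E)-7-{[(tert-butyldimethylsilyl)oxy]methyl}-4-hydroxy-11,15,19-trimethylicosa-6,10,14,18-tetraen-2-ynoate F3. Syn addition of the silylmethyl cuprate prepared from 20 and CuI (THF, −78 °C) places the CH2Si group on C4 and leaves the ester cis to the C5 hydroxyl, so the adduct should lactonise on work-up and rejoin the route at 23.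

Step 8, carbomagnesiation with the homofarnesyl reagent. Addition of a primary alkyl Grignard reagent to the internal alkyne may be slow, with reduction of the alkyne by β-hydride transfer and consumption of a large excess of the C16 reagent. The fallback is trans-hydrostannation followed by cross-coupling. Setting out from 7, ruthenium-catalysed hydroxyl-directed trans-hydrostannation ([Cp*RuCl]4 cat., Bu3SnH, CH2Cl2) should give (2Z,5R)-5-[(tert-butyldimethylsilyl)oxy]-2-(tributylstannyl)-7-(trimethylsilyl)hept-2-en-6-yn-1-ol F4. Iododestannylation (I2, CH2Cl2, 0 °C) should give (2Z,5R)-5-[(tert-butyldimethylsilyl)oxy]-2-iodo-7-(trimethylsilyl)hept-2-en-6-yn-1-ol F5 with retention. B-alkyl Suzuki–Miyaura coupling of F5 with alkylborane 11, generated from 10 as in the first stage of step 6 (PdCl2(dppf), AsPh3, Cs2CO3, DMF–THF–H2O, rt), proceeds with retention and rejoins the route at 16; steps 7 and the oxidation half of step 6 are then not needed.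

**Further compounds**
F1 | step 12 | (1E,3R,5E,9E,13E)-6-{[(tert-butyldimethylsilyl)oxy]methyl}-1-iodo-2-{[isopropoxy(dimethyl)silyl]methyl}-10,14,18-trimethylnonadeca-1,5,9,13,17-pentaen-3-ol | CC(C)=CCC/C(C)=C/CC/C(C)=C/CC/C(=C\C[C@@H](O)/C(C[Si](C)(C)OC(C)C)=C\I)CO[Si](C)(C)C(C)(C)C
F2 | step 12 | (1Z,3R,5E,9E,13E)-6-{[(tert-butyldimethylsilyl)oxy]methyl}-2-(hydroxymethyl)-1-iodo-10,14,18-trimethylnonadeca-1,5,9,13,17-pentaen-3-ol | CC(C)=CCC/C(C)=C/CC/C(C)=C/CC/C(=C\C[C@@H](O)/C(CO)=C\I)CO[Si](C)(C)C(C)(C)C
F3 | step 11 | methyl (4R,6E,10E,14E)-7-{[(tert-butyldimethylsilyl)oxy]methyl}-4-hydroxy-11,15,19-trimethylicosa-6,10,14,18-tetraen-2-ynoate | CC(C)=CCC/C(C)=C/CC/C(C)=C/CC/C(=C\C[C@@H](O)C#CC(=O)OC)CO[Si](C)(C)C(C)(C)C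
F4 | step 8 | (2Z,5R)-5-[(tert-butyldimethylsilyl)oxy]-2-(tributylstannyl)-7-(trimethylsilyl)hept-2-en-6-yn-1-ol | CCCC[Sn](CCCC)(CCCC)/C(CO)=C\C[C@@H](O[Si](C)(C)C(C)(C)C)C#C[Si](C)(C)C
F5 | step 8 | (2Z,5R)-5-[(tert-butyldimethylsilyl)oxy]-2-iodo-7-(trimethylsilyl)hept-2-en-6-yn-1-ol | I/C(CO)=C\C[C@@H](O[Si](C)(C)C(C)(C)C)C#C[Si](C)(C)C
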